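**Strategy.** Everything rests on disconnecting the epoxycyclohexanediol between the aryl carbinol carbon C1' and the adjacent ring methylene C6'. The feature exploited is the cis disposition, across the cyclohexane ring, of the C4' oxygen and the C1' hydroxyl: in the precursor O4' is joined to C6' through one extra carbonyl carbon, so that C4'–C6' sit in a γ-butyrolactone whose side chain is a cis-epoxy pyridyl ketone. The lactone lithium enolate adds to that ketone, closing the carbocycle as a 6-oxabicyclo[3.2.1]octanone and setting C1' through a chelated transition state. The bridging carbon is then removed by saponification and hydrodecarboxylation, and the decalin aldehyde is attached last.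

Key step: step 10

Remark: primed locants denote the cyclohexane unit (C1' = carbinol carbon on pyridone C5, C2'/C3' = epoxide carbons, C4' = secondary carbinol, C5'/C6' = methylenes). Compounds 1, 2, 9 and 19 and all named reagents are taken as commercial. The (R,R)-TsDPEN ruthenium catalyst is assumed to give the (R)-propargylic alcohol, as is usual for alkynyl ketones.

**Fragment A: epoxy aldehyde lactone**

Step 1
Reactants: 1 tert-butyldimethyl(prop-2-yn-1-yloxy)silane; 2 methyl 4-chloro-4-oxobutanoate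
Product: 3 methyl 7-[(tert-butyldimethylsilyl)oxy]-4-oxohept-5-ynoate
Conditions: PdCl2(PPh3)2 (2 mol %), CuI (4 mol %), Et3N (1.2 equiv), THF, rt
Reagents that add atoms: none
Why: Acyl Sonogashira coupling, in which the copper acetylide of 1 transmetallates to the acylpalladium chloride from 2 and reductive elimination should give the ynone without touching the methyl ester.

Step 2
Reactants: 3 methyl 7-[(tert-butyldimethylsilyl)oxy]-4-oxohept-5-ynoate
Product: 4 methyl (4R)-7-[(tert-butyldimethylsilyl)oxy]-4-hydroxyhept-5-ynoate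
Conditions: Ru[(R,R)-TsDPEN](p-cymene) (preformed 16-electron amido complex, 1 mol %), i-PrOH, 25 °C
Reagents that add atoms: none
Why: Noyori asymmetric transfer hydrogenation of an alkynyl ketone, where the alkynyl group takes the place of aryl in the outer-sphere transition state, so the (R,R)-catalyst should deliver hydride to give the (4R)-alcohol (C4') under neutral conditions that leave the ester open-chain.

Step 3
Reactants: 4 methyl (4R)-7-[(tert-butyldimethylsilyl)oxy]-4-hydroxyhept-5-ynoate
Product: 5 methyl (4R,5Z)-7-[(tert-butyldimethylsilyl)oxy]-4-hydroxyhept-5-enoate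
Conditions: H2 (1 atm), Pd/CaCO3 poisoned with Pb(OAc)2 (Lindlar catalyst), quinoline, EtOAc, rt
Reagents that add atoms: none
Why: Lindlar semihydrogenation adds hydrogen syn on the poisoned palladium surface and should stop at the Z-alkene.

Step 4
Reactants: 5 methyl (4R,5Z)-7-[(tert-butyldimethylsilyl)oxy]-4-hydroxyhept-5-enoate
Product: 6 methyl (4R)-4-[(2S,3R)-3-{[(tert-butyldimethylsilyl)oxy]methyl}oxiran-2-yl]-4-hydroxybutanoate
Conditions: mCPBA (1.3 equiv), NaHCO3, CH2Cl2, 0 °C
Reagents that add atoms: mCPBA, OOC(=O)c1cccc(Cl)c1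
Why: Henbest hydroxyl-directed epoxidation: the Z-allylic alcohol reacts through the conformer that minimises 1,3-allylic strain (C4'–H in the alkene plane) and the hydrogen-bonded peracid delivers oxygen to the hydroxyl face, giving the threo cis-epoxy alcohol and so setting C2' and C3' from C4'.

Step 5
Reactants: 6 methyl (4R)-4-[(2S,3R)-3-{[(tert-butyldimethylsilyl)oxy]methyl}oxiran-2-yl]-4-hydroxybutanoate
Product: 7 (5R)-5-[(2S,3R)-3-(hydroxymethyl)oxiran-2-yl]oxolan-2-one
Conditions: camphorsulfonic acid (0.1 equiv), MeOH, 0 °C; then solvent exchange to CH2Cl2, rt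
Reagents that add atoms: none
Why: Acid-catalysed methanolysis of the primary silyl ether and lactonisation of the γ-hydroxy ester (driven by removal of methanol) should occur without touching the epoxide or any stereocentre.

Step 6
Reactants: 7 (5R)-5-[(2S,3R)-3-(hydroxymethyl)oxiran-2-yl]oxolan-2-one
Product: 8 (2S,3S)-3-[(2R)-5-oxooxolan-2-yl]oxirane-2-carbaldehyde
Conditions: Dess–Martin periodinane, NaHCO3, CH2Cl2, 0 °C; used directly
Reagents that add atoms: none
Why: Dess–Martin oxidation converts the primary alcohol to the aldehyde under buffered, non-epimerising conditions that epoxides and lactones tolerate.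

**Fragment B: pyridine core and cyclohexane unit**

Step 7
Reactants: 9 5-bromo-2,4-dichloropyridine
Product: 10 5-bromo-2,4-bis[2-(trimethylsilyl)ethoxy]pyridine
Conditions: 2-(trimethylsilyl)ethanol (2.5 equiv), NaH (2.5 equiv), DMF, 0 → 90 °C
Reagents that add atoms: 2-(trimethylsilyl)ethanol, C[Si](C)(C)CCO
Why: Twofold nucleophilic aromatic substitution at the activated 4- and 2-positions should leave the unactivated 5-bromide in place and install fluoride-labile pyridone protection.

Step 8
Reactants: 10 5-bromo-2,4-bis[2-(trimethylsilyl)ethoxy]pyridine; 8 (2S,3S)-3-[(2R)-5-oxooxolan-2-yl]oxirane-2-carbaldehyde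
Product: 12 (5R)-5-[(2S,3R)-3-{[4,6-bis(2-(trimethylsilyl)ethoxy)pyridin-3-yl](hydroxy)methyl}oxiran-2-yl]oxolan-2-one (both carbinol epimers), via pyridyllithium 11 (not isolated)
Conditions: n-BuLi (1.05 equiv), THF, −78 °C, 15 min; then 8 (1.0 equiv), THF, −78 °C; aq NH4Cl
Reagents that add atoms: none
Why: Bromine–lithium exchange followed by 1,2-addition to the aldehyde, which at −78 °C is far more electrophilic than the lactone or epoxide; the new carbinol centre is uncontrolled and is erased in step 9.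

Step 9
Reactants: 12 (5R)-5-[(2S,3R)-3-{[4,6-bis(2-(trimethylsilyl)ethoxy)pyridin-3-yl](hydroxy)methyl}oxiran-2-yl]oxolan-2-one
Product: 13 (5R)-5-[(2S,3S)-3-{4,6-bis[2-(trimethylsilyl)ethoxy]pyridine-3-carbonyl}oxiran-2-yl]oxolan-2-one
Conditions: Dess–Martin periodinane, NaHCO3, CH2Cl2, 0 °C → rt
Reagents that add atoms: none
Why: Dess–Martin oxidation of the secondary carbinol converges both epimers on the cis-epoxy aryl ketone, which has no enolisable hydrogen.

Step 10
Reactants: 13 (5R)-5-[(2S,3S)-3-{4,6-bis[2-(trimethylsilyl)ethoxy]pyridine-3-carbonyl}oxiran-2-yl]oxolan-2-one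
Product: 15 (1S,2R,3S,4S,5R)-2-{4,6-bis[2-(trimethylsilyl)ethoxy]pyridin-3-yl}-3,4-epoxy-2-hydroxy-6-oxabicyclo[3.2.1]octan-7-one, via lithium enolate 14 (not isolated)
Conditions: LiN(SiMe3)2 (1.1 equiv), THF (0.02 M), −78 °C, 1 h; AcOH in THF, −78 °C
Reagents that add atoms: none
Why: LiN(SiMe3)2 removes the only acidic C–H (C6', α to the lactone carbonyl; the aryl epoxy ketone has no enolisable hydrogen) and lithium enolate 14 adds to the C1' ketone. The closest known reaction type is the intramolecular aldol addition of an ester or lactone enolate to a ketone, here giving a bridged lactone. The single ring closed is the carbocycle, by a 6-(enolexo)-exo-trig closure across the α- and γ-carbons of the butyrolactone. C6' can bond only on the lactone face that carries the C4' side chain, and C1' is set by the lithium-chelated closed transition state, which holds the ketone oxygen gauche to the enolate C–O bond and so places O1' on the face of the lactone bridge, cis to O4', with the aryl group on the epoxide face; C2', C3' and C4' come unchanged from 13. The step needs 1,2-addition to win over epoxide opening by the enolate (4-exo or 5-endo, both disfavoured), intermolecular Claisen condensation and retro-aldol, which is secured by the cis-epoxide turn that holds C1' over C6', by low temperature and dilution, and by the cold acetic acid quench.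

Step 11
Reactants: 15 (1S,2R,3S,4S,5R)-2-{4,6-bis[2-(trimethylsilyl)ethoxy]pyridin-3-yl}-3,4-epoxy-2-hydroxy-6-oxabicyclo[3.2.1]octan-7-one
Product: 16 (1S,2R,3S,5R,6S)-2-{4,6-bis[2-(trimethylsilyl)ethoxy]pyridin-3-yl}-2,5-dihydroxy-7-oxabicyclo[4.1.0]heptane-3-carboxylic acid
Conditions: LiOH·H2O (3 equiv), THF/H2O 3:1, 0 °C → rt; then 0.5 M HCl to pH 4, 0 °C
Reagents that add atoms: lithium hydroxide, [Li+].[OH-]
Why: Saponification by acyl–oxygen cleavage opens the bridge without touching a stereocentre; the β-hydroxy carboxylate should not undergo retro-aldol and the cis-3-hydroxy acid should not relactonise without acyl activation.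

Step 12
Reactants: 16 (1S,2R,3S,5R,6S)-2-{4,6-bis[2-(trimethylsilyl)ethoxy]pyridin-3-yl}-2,5-dihydroxy-7-oxabicyclo[4.1.0]heptane-3-carboxylic acid
Product: 17 (1S,2R,5R,6S)-2-{4,6-bis[2-(trimethylsilyl)ethoxy]pyridin-3-yl}-7-oxabicyclo[4.1.0]heptane-2,5-diol
Conditions: 9-mesityl-10-phenylacridinium tetrafluoroborate (5 mol %), PhSSPh (10 mol %), i-Pr2NEt (20 mol %), CF3CH2OH, 450 nm LEDs, rt
Reagents that add atoms: none
Why: Acridinium photoredox hydrodecarboxylation: the carboxylate is oxidised by the excited acridinium, loses CO2 and the secondary C6' radical takes hydrogen from thiophenol, so the temporary carbon and its stereocentre are removed without an activated acyl intermediate that could relactonise.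

Step 13
Reactants: 17 (1S,2R,5R,6S)-2-{4,6-bis[2-(trimethylsilyl)ethoxy]pyridin-3-yl}-7-oxabicyclo[4.1.0]heptane-2,5-diol
Product: 18 2,5-bis(triethylsilyl) ether of 17
Conditions: Et3SiOTf (3 equiv), 2,6-lutidine (5 equiv), CH2Cl2, −78 → 0 °C
Reagents that add atoms: triethylsilyl trifluoromethanesulfonate, CC[Si](CC)(CC)OS(=O)(=O)C(F)(F)F
Why: Silyl triflate silylation caps both the secondary and the tertiary hydroxyl so that no acidic proton interferes with the lithiation of step 20.

**Fragment C: decalin aldehyde**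

Step 14
Reactants: 19 (S)-citronellol
Product: 20 (2E,6S)-8-hydroxy-2,6-dimethyloct-2-enal
Conditions: methacrolein (5 equiv), second-generation Hoveyda–Grubbs catalyst (5 mol %), CH2Cl2, 40 °C
Reagents that add atoms: methacrolein, CC(=C)C=O
Why: Olefin cross-metathesis exchanges the isopropylidene terminus for the 2-methyl-enal unit with loss of volatile 2-methylpropene, and should give the E-enal as the thermodynamic isomer.

Step 15
Reactants: 20 (2E,6S)-8-hydroxy-2,6-dimethyloct-2-enal
Product: 21 (2E,4E,8S)-10-hydroxy-N-methoxy-N,4,8-trimethyldeca-2,4-dienamide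
Conditions: diethyl [2-(methoxy(methyl)amino)-2-oxoethyl]phosphonate (1.3 equiv), LiCl, DBU, MeCN, 0 °C → rt
Reagents that add atoms: diethyl [2-(methoxy(methyl)amino)-2-oxoethyl]phosphonate, CCOP(=O)(OCC)CC(=O)N(C)OC
Why: Horner–Wadsworth–Emmons olefination under Masamune–Roush conditions tolerates the free hydroxyl and should give the E,E-dienyl Weinreb amide.

Step 16
Reactants: 21 (2E,4E,8S)-10-hydroxy-N-methoxy-N,4,8-trimethyldeca-2,4-dienamide
Product: 23 (2E,4E,8S,10E)-N-methoxy-N,4,8-trimethyl-12-oxododeca-2,4,10-trienamide, via aldehyde 22 (not isolated)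
Conditions: Dess–Martin periodinane, NaHCO3, CH2Cl2, 0 °C → rt; then Ph3P=CHCHO (1.5 equiv), 40 °C
Reagents that add atoms: (triphenylphosphoranylidene)acetaldehyde, O=CC=P(c1ccccc1)(c1ccccc1)c1ccccc1
Why: Dess–Martin oxidation followed in the same flask by Wittig reaction with the stabilised formyl ylide should extend the aldehyde to the E-enal.

Step 17
Reactants: 23 (2E,4E,8S,10E)-N-methoxy-N,4,8-trimethyl-12-oxododeca-2,4,10-trienamide
Product: 24 (1R,2S,4aS,7S,8aS)-1-formyl-N-methoxy-N,4,7-trimethyl-1,2,4a,5,6,7,8,8a-octahydronaphthalene-2-carboxamide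
Conditions: toluene (0.01 M), BHT (cat.), 140 °C, sealed tube
Reagents that add atoms: none
Why: Thermal intramolecular Diels–Alder reaction: the E-enal places the formyl group endo, which gives the trans ring fusion (the C4 methyl on the diene adds a bias against the cis-fused transition state); the C7 methyl sits equatorial in the chair-like tether and sets the absolute sense at C1, C4a and C8a; the E,E-diene leaves the amide pseudoaxial at C2, which is corrected in step 19.

Step 18
Reactants: 24 (1R,2S,4aS,7S,8aS)-1-formyl-N-methoxy-N,4,7-trimethyl-1,2,4a,5,6,7,8,8a-octahydronaphthalene-2-carboxamide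
Product: 25 (1R,2R,4aS,7S,8aR)-N-methoxy-N,4,7-trimethyl-1-[(1E)-prop-1-en-1-yl]-1,2,4a,5,6,7,8,8a-octahydronaphthalene-2-carboxamide
Conditions: CrCl2 (8 equiv), CH3CHI2 (2 equiv), THF, rt
Reagents that add atoms: 1,1-diiodoethane, CC(I)I
Why: Takai–Utimoto olefination through a geminal dichromium species should convert the aldehyde into the E-propenyl group chemoselectively, without base and so without epimerising C1.

Step 19
Reactants: 25 (1R,2R,4aS,7S,8aR)-N-methoxy-N,4,7-trimethyl-1-[(1E)-prop-1-en-1-yl]-1,2,4a,5,6,7,8,8a-octahydronaphthalene-2-carboxamide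
Product: 27 (1R,2S,4aS,7S,8aR)-4,7-dimethyl-1-[(1E)-prop-1-en-1-yl]-1,2,4a,5,6,7,8,8a-octahydronaphthalene-2-carbaldehyde, via pseudoaxial aldehyde 26 (not isolated)
Conditions: i-Bu2AlH (1.5 equiv), THF, −78 °C; Rochelle salt work-up; crude aldehyde, DBU (0.5 equiv), CH2Cl2, rt
Reagents that add atoms: none
Why: Weinreb amide reduction stops at the aldehyde through the chelated aluminium hemiaminal, and base-mediated epimerisation through the dienolate (reprotonated at the α-carbon) should move the formyl group to the pseudoequatorial, 1,2-trans position, the thermodynamic epimer, which sets C2.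

**Endgame**

Step 20
Reactants: 18 2,5-bis(triethylsilyl) ether of 17; 27 (1R,2S,4aS,7S,8aR)-4,7-dimethyl-1-[(1E)-prop-1-en-1-yl]-1,2,4a,5,6,7,8,8a-octahydronaphthalene-2-carbaldehyde
Product: 29 secondary carbinol joining pyridine C3 to the decalin (both carbinol epimers), via 3-lithiopyridine 28 (not isolated)
Conditions: t-BuLi (1.1 equiv), THF, −78 → −40 °C, 30 min; then 27 (1.0 equiv), −78 °C; aq NH4Cl
Reagents that add atoms: none
Why: Directed ortho-metalation at C3, the only position flanked by two alkoxy groups, followed by 1,2-addition to the aldehyde; the new carbinol centre is uncontrolled and is erased in step 21.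

Step 21
Reactants: 29 secondary carbinol joining pyridine C3 to the decalin
Product: 30 fully protected ketone (3-decalinoyl-2,4-bis[2-(trimethylsilyl)ethoxy]pyridine carrying the bis(triethylsilyl) epoxycyclohexyl unit at C5)
Conditions: Dess–Martin periodinane, NaHCO3, CH2Cl2, 0 °C → rt
Reagents that add atoms: none
Why: Dess–Martin oxidation of the hindered diaryl-type carbinol under buffered conditions should give the ketone while the C2 stereocentre stays in its stable equatorial arrangement.

Step 22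
Reactants: 30 fully protected ketone
Product: 31 target, 5-[(1S,2R,5R,6S)-2,5-dihydroxy-7-oxabicyclo[4.1.0]heptan-2-yl]-3-{[(1R,2S,4aS,7S,8aR)-4,7-dimethyl-1-[(1E)-prop-1-en-1-yl]-1,2,4a,5,6,7,8,8a-octahydronaphthalen-2-yl]carbonyl}-4-hydroxypyridin-2(1H)-one
Conditions: Bu4NF (6 equiv), AcOH (6 equiv), THF, 0 °C → rt (40 °C if needed)
Reagents that add atoms: none
Why: Fluoride-mediated global desilylation: the triethylsilyl ethers cleave at silicon and the two 2-(trimethylsilyl)ethyl ethers fragment to ethene and the pyridinolate, which tautomerises to the 4-hydroxy-2-pyridone; the acetic acid buffer should prevent base-induced epoxide migration and C2 epimerisation.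

**Compound list**

1 | tert-butyldimethyl(prop-2-yn-1-yloxy)silane | C#CCO[Si](C)(C)C(C)(C)C | starting material
2 | methyl 4-chloro-4-oxobutanoate | COC(=O)CCC(Cl)=O | starting material
3 | methyl 7-[(tert-butyldimethylsilyl)oxy]-4-oxohept-5-ynoate | COC(=O)CCC(=O)C#CCO[Si](C)(C)C(C)(C)C | intermediate
4 | methyl (4R)-7-[(tert-butyldimethylsilyl)oxy]-4-hydroxyhept-5-ynoate | COC(=O)CC[C@@H](O)C#CCO[Si](C)(C)C(C)(C)C | intermediate
5 | methyl (4R,5Z)-7-[(tert-butyldimethylsilyl)oxy]-4-hydroxyhept-5-enoate | COC(=O)CC[C@@H](O)/C=C\CO[Si](C)(C)C(C)(C)C | intermediate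
6 | methyl (4R)-4-[(2S,3R)-3-{[(tert-butyldimethylsilyl)oxy]methyl}oxiran-2-yl]-4-hydroxybutanoate (cis-epoxide, threo to the carbinol) | COC(=O)CC[C@@H](O)[C@@H]1O[C@@H]1CO[Si](C)(C)C(C)(C)C | intermediate
7 | (5R)-5-[(2S,3R)-3-(hydroxymethyl)oxiran-2-yl]oxolan-2-one | O=C1CC[C@@H](O1)[C@@H]2O[C@@H]2CO | intermediate
8 | (2S,3S)-3-[(2R)-5-oxooxolan-2-yl]oxirane-2-carbaldehyde | O=C1CC[C@@H](O1)[C@@H]2O[C@@H]2C=O | intermediate
9 | 5-bromo-2,4-dichloropyridine | Clc1cc(Cl)c(Br)cn1 | starting material
10 | 5-bromo-2,4-bis[2-(trimethylsilyl)ethoxy]pyridine | Brc1cnc(OCC[Si](C)(C)C)cc1OCC[Si](C)(C)C | intermediate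
11 | {4,6-bis[2-(trimethylsilyl)ethoxy]pyridin-3-yl}lithium | [Li]c1cnc(OCC[Si](C)(C)C)cc1OCC[Si](C)(C)C | intermediate
12 | (5R)-5-[(2S,3R)-3-{[4,6-bis(2-(trimethylsilyl)ethoxy)pyridin-3-yl](hydroxy)methyl}oxiran-2-yl]oxolan-2-one, both carbinol epimers | O=C1CC[C@@H](O1)[C@@H]2O[C@@H]2C(O)c3cnc(OCC[Si](C)(C)C)cc3OCC[Si](C)(C)C | intermediate
13 | (5R)-5-[(2S,3S)-3-{4,6-bis[2-(trimethylsilyl)ethoxy]pyridine-3-carbonyl}oxiran-2-yl]oxolan-2-one | O=C1CC[C@@H](O1)[C@@H]2O[C@@H]2C(=O)c3cnc(OCC[Si](C)(C)C)cc3OCC[Si](C)(C)C | intermediate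
14 | lithium enolate of 13 (lithium 4,5-dihydrofuran-2-olate) | [Li]OC1=CC[C@@H](O1)[C@@H]2O[C@@H]2C(=O)c3cnc(OCC[Si](C)(C)C)cc3OCC[Si](C)(C)C | intermediate
15 | (1S,2R,3S,4S,5R)-2-{4,6-bis[2-(trimethylsilyl)ethoxy]pyridin-3-yl}-3,4-epoxy-2-hydroxy-6-oxabicyclo[3.2.1]octan-7-one (hydroxyl syn, epoxide anti to the lactone bridge) | c1(cnc(OCC[Si](C)(C)C)cc1OCC[Si](C)(C)C)[C@]2(O)[C@@H]4C[C@@H](OC4=O)[C@@H]3O[C@@H]32 | intermediate
16 | (1S,2R,3S,5R,6S)-2-{4,6-bis[2-(trimethylsilyl)ethoxy]pyridin-3-yl}-2,5-dihydroxy-7-oxabicyclo[4.1.0]heptane-3-carboxylic acid | c1(cnc(OCC[Si](C)(C)C)cc1OCC[Si](C)(C)C)[C@]2(O)[C@@H](C(=O)O)C[C@@H](O)[C@@H]3O[C@@H]32 | intermediate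
17 | (1S,2R,5R,6S)-2-{4,6-bis[2-(trimethylsilyl)ethoxy]pyridin-3-yl}-7-oxabicyclo[4.1.0]heptane-2,5-diol | c1(cnc(OCC[Si](C)(C)C)cc1OCC[Si](C)(C)C)[C@]2(O)CC[C@@H](O)[C@@H]3O[C@@H]32 | intermediate
18 | 2,5-bis(triethylsilyl) ether of 17 (same configuration) | c1(cnc(OCC[Si](C)(C)C)cc1OCC[Si](C)(C)C)[C@]2(O[Si](CC)(CC)CC)CC[C@@H](O[Si](CC)(CC)CC)[C@@H]3O[C@@H]32 | intermediate
19 | (S)-citronellol, (3S)-3,7-dimethyloct-6-en-1-ol | OCC[C@@H](C)CCC=C(C)C | starting material
20 | (2E,6S)-8-hydroxy-2,6-dimethyloct-2-enal | OCC[C@@H](C)CC/C=C(\C)C=O | intermediate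
21 | (2E,4E,8S)-10-hydroxy-N-methoxy-N,4,8-trimethyldeca-2,4-dienamide | OCC[C@@H](C)CC/C=C(C)/C=C/C(=O)N(C)OC | intermediate
22 | (2E,4E,8S)-N-methoxy-N,4,8-trimethyl-10-oxodeca-2,4-dienamide | O=CC[C@@H](C)CC/C=C(C)/C=C/C(=O)N(C)OC | intermediate
23 | (2E,4E,8S,10E)-N-methoxy-N,4,8-trimethyl-12-oxododeca-2,4,10-trienamide | O=C/C=C/C[C@@H](C)CC/C=C(C)/C=C/C(=O)N(C)OC | intermediate
24 | (1R,2S,4aS,7S,8aS)-1-formyl-N-methoxy-N,4,7-trimethyl-1,2,4a,5,6,7,8,8a-octahydronaphthalene-2-carboxamide (trans-fused, formyl equatorial, amide pseudoaxial) | O=C[C@@H]1[C@H]2C[C@@H](C)CC[C@@H]2C(C)=C[C@@H]1C(=O)N(C)OC | intermediate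
25 | (1R,2R,4aS,7S,8aR)-N-methoxy-N,4,7-trimethyl-1-[(1E)-prop-1-en-1-yl]-1,2,4a,5,6,7,8,8a-octahydronaphthalene-2-carboxamide | C/C=C/[C@@H]1[C@H]2C[C@@H](C)CC[C@@H]2C(C)=C[C@@H]1C(=O)N(C)OC | intermediate
26 | (1R,2R,4aS,7S,8aR)-4,7-dimethyl-1-[(1E)-prop-1-en-1-yl]-1,2,4a,5,6,7,8,8a-octahydronaphthalene-2-carbaldehyde (formyl pseudoaxial) | C/C=C/[C@@H]1[C@H]2C[C@@H](C)CC[C@@H]2C(C)=C[C@@H]1C=O | intermediate
27 | (1R,2S,4aS,7S,8aR)-4,7-dimethyl-1-[(1E)-prop-1-en-1-yl]-1,2,4a,5,6,7,8,8a-octahydronaphthalene-2-carbaldehyde (formyl pseudoequatorial) | C/C=C/[C@@H]1[C@H]2C[C@@H](C)CC[C@@H]2C(C)=C[C@H]1C=O | intermediate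
28 | 3-lithio derivative of 18 (lithium between the two silylethoxy groups) | c1(cnc(OCC[Si](C)(C)C)c([Li])c1OCC[Si](C)(C)C)[C@]2(O[Si](CC)(CC)CC)CC[C@@H](O[Si](CC)(CC)CC)[C@@H]3O[C@@H]32 | intermediate
29 | carbinol from 28 and 27: {2,4-bis[2-(trimethylsilyl)ethoxy]-5-[bis(triethylsilyloxy)epoxycyclohexyl]pyridin-3-yl}(decalin-2-yl)methanol, both carbinol epimers | C/C=C/[C@@H]1[C@H]2C[C@@H](C)CC[C@@H]2C(C)=C[C@H]1C(O)c1c(OCC[Si](C)(C)C)c([C@]2(O[Si](CC)(CC)CC)CC[C@@H](O[Si](CC)(CC)CC)[C@@H]3O[C@@H]32)cnc1OCC[Si](C)(C)C | intermediate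
30 | ketone from 29 (fully protected target) | C/C=C/[C@@H]1[C@H]2C[C@@H](C)CC[C@@H]2C(C)=C[C@H]1C(=O)c1c(OCC[Si](C)(C)C)c([C@]2(O[Si](CC)(CC)CC)CC[C@@H](O[Si](CC)(CC)CC)[C@@H]3O[C@@H]32)cnc1OCC[Si](C)(C)C | intermediate
31 | CNP0494338.1, 5-[(1S,2R,5R,6S)-2,5-dihydroxy-7-oxabicyclo[4.1.0]heptan-2-yl]-3-{[(1R,2S,4aS,7S,8aR)-4,7-dimethyl-1-[(1E)-prop-1-en-1-yl]-1,2,4a,5,6,7,8,8a-octahydronaphthalen-2-yl]carbonyl}-4-hydroxypyridin-2(1H)-one | C/C=C/[C@@H]1[C@H]2C[C@@H](C)CC[C@@H]2C(C)=C[C@H]1C(=O)c1c(O)c([C@]2(O)CC[C@@H](O)[C@@H]3O[C@@H]32)c[nH]c1=O | target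

**Step count.** 22 steps in total. The longest linear sequence is 15 steps (steps 1–6, 8–13, 20–22).

**Steps most likely to fail**

Step 10 (key aldol). The bridged lithium aldolate may revert by retro-aldol, or the enolate may be lost to proton transfer or intermolecular condensation before it reaches the ketone. The fallback starts from 13 and traps the enolate as it forms, by deprotonation with LiN(i-Pr)2 in the presence of Me3SiCl at −78 °C, to give the trimethylsilyl ketene acetal F1. A catalytic amount of Bu4N[Ph3SiF2] then triggers an intramolecular Mukaiyama aldol addition in which the silyl group passes to the new alkoxide, so the adduct cannot revert; this should give the trimethylsilyl ether of the bridged lactone F2. Mild methanolysis (citric acid, MeOH) returns to the route at 15. The transition state is open here, so the C1' configuration would have to be checked.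

Step 17 (intramolecular Diels–Alder). The acceptor-substituted dienamide may react sluggishly with the electron-poor enal, so that the temperature needed erodes the endo preference or the enal polymerises. The fallback reverses the order of olefination and cycloaddition. From 23, Takai–Utimoto olefination of the enal (CrCl2, CH3CHI2) gives the tetraenamide F3, in which the dienophile is an electron-richer diene terminus matched to the dienamide. Cycloaddition with inverse electron demand, promoted by Me2AlCl complexed to the amide, should then give the propenyl decalin directly, returning to the route at 25.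

Step 12 (hydrodecarboxylation). The excited acridinium may oxidise the electron-rich dialkoxypyridine in competition with the carboxylate, so that decarboxylation stalls or the arene degrades. The fallback is a Barton radical decarboxylation with the hydroxyls masked first, so that acyl activation cannot relactonise. From 16, Et3SiOTf and 2,6-lutidine silylate both hydroxyls and the acid, and aqueous work-up hydrolyses the silyl ester to the bis(triethylsilyl) acid F4. EDC·HCl and 2-mercaptopyridine N-oxide give the thiohydroxamate (Barton) ester F5, and visible light with t-BuSH should reduce it to the bis-silyl ether, returning to the route at 18 and making step 13 unnecessary.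

**Further compounds**

F1 | step 10 | trimethylsilyl ketene acetal of 13 | C[Si](C)(C)OC1=CC[C@@H](O1)[C@@H]2O[C@@H]2C(=O)c3cnc(OCC[Si](C)(C)C)cc3OCC[Si](C)(C)C
F2 | step 10 | trimethylsilyl ether of 15 | c1(cnc(OCC[Si](C)(C)C)cc1OCC[Si](C)(C)C)[C@]2(O[Si](C)(C)C)[C@@H]4C[C@@H](OC4=O)[C@@H]3O[C@@H]32
F3 | step 17 | (2E,4E,8S,10E,12E)-N-methoxy-N,4,8-trimethyltetradeca-2,4,10,12-tetraenamide | C/C=C/C=C/C[C@@H](C)CC/C=C(C)/C=C/C(=O)N(C)OC
F4 | step 12 | 2,5-bis(triethylsilyl) ether of acid 16 | c1(cnc(OCC[Si](C)(C)C)cc1OCC[Si](C)(C)C)[C@]2(O[Si](CC)(CC)CC)[C@@H](C(=O)O)C[C@@H](O[Si](CC)(CC)CC)[C@@H]3O[C@@H]32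
F5 | step 12 | 2-thioxopyridin-1(2H)-yl ester (Barton ester) of F4 | c1(cnc(OCC[Si](C)(C)C)cc1OCC[Si](C)(C)C)[C@]2(O[Si](CC)(CC)CC)[C@@H](C(=O)On4ccccc4=S)C[C@@H](O[Si](CC)(CC)CC)[C@@H]3O[C@@H]32
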